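**Remarks on the chemistry**

- Atom labels in the text follow the azulene numbering of the target: C1, C2, C3 (isopropyl carbinol), C3a (ring-fusion CH), C4 (ester carbon), C5=C6 (methyl on C6), C7, C8, C8a (quaternary, methyl). The systematic names of 5 and 6 count the ketone carbon as C1, which is C3 of this numbering. From 7 on, the names keep the target numbering.
- Rh2(OAc)4 is achiral, so the ring-expanded trienone 5 is formed as a racemate and is written without a configuration. Its single stereocentre is removed in step 4.

## Analysis of the target

Target 16 is the 3-hydroxy-4-methoxybenzoate (isovanillate) of a daucane-type sesquiterpene diol. Its core is a cis-fused bicyclo[5.3.0]decane: a cyclopentane (C1, C2, C3, C3a, C8a) with a tertiary isopropyl carbinol at C3, fused to a cycloheptene (C3a, C4 to C8, C8a) with the secondary allylic ester at C4, a C5=C6 alkene with a methyl on C6, and an angular methyl on quaternary C8a. The four stereocentres C8a (R), C3a (S), C3 (R) and C4 (R) are clustered around C3a. 3a-H and the 8a-methyl are cis; the C3 hydroxyl and the C4 acyloxy group are syn to each other on the concave face, opposite to 3a-H; the isopropyl group shares the convex face with 3a-H and the angular methyl. The sensitive parts are the allylic benzoate (ionisation, acyl transfer to the neighbouring tertiary hydroxyl under base), the tertiary alcohol (dehydration under acid), the free phenol and the trisubstituted alkene, so the ester is made last under near-neutral conditions. The difficulties are the all-carbon quaternary centre C8a, which cannot be relayed from a neighbour and so must carry the absolute configuration, the seven-membered ring, and an oxygen at C4 on the more hindered face. The strategy rests on one feature: C4, C5, C6, C7, C8 and C8a, with the methyl-bearing C6 para to C8a, are the carbons of a p-tolyl ring in which C4 and C8a were once bonded; C3a is a single carbon inserted between them; and C1, C2 and oxygenated C3 are a three-carbon acyl chain on C8a. Read this way, the bicycle is 3-(4-methylphenyl)propanoic acid 1 plus one carbon.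

## Retrosynthetic reasoning

**Ester and phenol.** The ester C4–O–C(=O) bond of 16 is cut first. The allylic benzoate and the free phenol are the most fragile parts, and the acid half is a separate commercial unit, isovanillic acid 12. The cut gives diol 11 and, with the phenol masked as a silyl ether, acid 14. The forward acylation has to distinguish the secondary C4 hydroxyl from the hindered tertiary C3 hydroxyl, and the silyl ether of 15 has to come off without touching the ester.

**C4 oxygen and alkene position.** In 11 the C4 oxygen is allylic to C5=C6 and 1,3-syn to the C3 hydroxyl. A retrosynthetic 1,4-transposition (C4–OH, C5=C6, C7–H back to a C4–C5 epoxide beside a C6=C7 alkene) leads to vinyl epoxide 10. Removing the epoxide oxygen leads to dienol 9, whose tertiary hydroxyl is homoallylic to C4=C5. The cut is made here because the C3 hydroxyl sits on the concave face, where the C4 oxygen must go, and can deliver an oxidant to a face that an undirected reagent would avoid. The forward steps must epoxidise only the C4=C5 bond of a 1,3-diene and then open the epoxide reductively with protonation at C7.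

**C3–isopropyl bond.** Cutting this bond of 9 gives ketone 8 and an isopropyl nucleophile. 1,2-Addition is the right polarity: the nucleophile should enter on the convex face, anti to the C3a–C4 bond, leaving the oxygen on the concave face. The forward reaction has to outrun enolisation of the acidic C3a–H.

**C8a–methyl bond and C3a–H.** Cutting both in 8 corresponds to conjugate addition of a methyl nucleophile to the enone C3(=O)–C3a=C8a of trienone 6, then α-protonation of trienolate 7. Since 6 is achiral, this is where the absolute configuration enters (C8a); C3a follows from it in the protonation. No other handle for the quaternary carbon exists, and the disconnection returns a flat, fully unsaturated bicycle.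

**Key disconnection.** Trienone 6 is the conjugated isomer of cycloheptatriene 5, differing only in the place of one hydrogen. In 5 the bonds C3a–C8a and C3a–C4 are cut together: C3a is taken out as a carbene carbon, the C4–C8a bond is restored (norcaradiene 4), and C4 to C8a become the p-tolyl ring of diazoketone 3. This double cut is preferred to any cut inside the seven-membered ring because it reduces a bicyclic medium-ring problem to an acyclic aryl ketone at once. Eleven of the fifteen skeletal carbons, the C3 oxygen and the C6 methyl are accounted for, and the symmetry of the para-substituted ring removes any regiochemical question. The forward step must make the carbenoid add to the arene π bond beside the tether and not insert into a C–H bond.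

**Diazoketone.** Diazoketone 3 is cut at C3–C3a into acid chloride 2 and a one-carbon diazo component; 2 comes from commercial acid 1.

## Alternatives that were turned down

**Alternative 1:** vinylcarbenoid cyclopropanation and Cope rearrangement.
- Disconnection: the seven-membered ring is cut at C5–C6 and C8–C8a into a three-carbon vinylcarbenoid unit (C6, C7, C8, from methyl 2-diazobut-3-enoate A2) and a four-carbon diene (C5=C4–C3a=C8a), the siloxydiene A3, a 2-methylcyclopentene with C3 masked as a ketal.
- Forward key step: Rh2(R-DOSP)4, the dirhodium tetrakis[N-(dodecylbenzenesulfonyl)prolinate] catalyst, would decompose A2; the carbenoid would cyclopropanate the terminal enol ether alkene of A3, and the cis-divinylcyclopropane would rearrange to cycloheptadiene A1.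
- For it: an established type of catalytic asymmetric reaction sets quaternary C8a, and A1 already carries oxygen at C3 and C4.
- Against it: the Cope step must create the quaternary centre at a fully substituted alkene terminus. A1 has its alkene at C6=C7 and an ester where 16 has a methyl, so an ester-to-methyl reduction and an alkene shift to C5=C6 are needed. Unmasking C3 and C4 gives a 1,3-dicarbonyl array across C3a that must be differentiated before isopropyl addition and C4 reduction. C3a is still set by a protonation.
- Comparison: for absolute configuration at C8a, Alternative 1 is the stronger plan. The chosen route offers a bicyclic core with the C6 methyl and the right oxidation pattern three steps from a commercial acid, with no functional-group interconversion at C6; Alternative 1 would be considerably longer.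

**Alternative 2:** desymmetrising homoenolate conjugate addition and aldol closure.
- Disconnection: both bonds joining the five-membered ring to the seven-membered ring, C1–C8a and C3–C3a, are cut. This gives the symmetric cross-conjugated dienone A5 (3,6-dimethylcyclohepta-2,6-dien-1-one) and a C1–C2–C3 homoenolate carrying the isopropyl ketone, generated from cyclopropanol A6.
- Forward key step: Cu(OTf)2 with a chiral phosphoramidite would add the zinc homoenolate (A6 with Et2Zn) to one of the two homotopic enone arms, and the zinc enolate would close onto the isopropyl ketone to give hydroxy enone A4.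
- For it: maximal convergence. All fifteen core carbons and three of the four stereocentres arrive in one step, and A4 is one ketone reduction and one acylation from 16; hydride attack on the convex face would place the C4 oxygen correctly.
- Against it: one step carries two unproven demands. These are enantioselective conjugate addition of a homoenolate to a β,β-disubstituted enone deactivated by cross-conjugation, and a diastereoselective aldol onto a hindered, enolisable ketone whose adduct can revert by retro-aldol. A5 is not commercial.
- Comparison: Alternative 2 is clearly shorter and would be the better route if its key step worked. Both routes rest the C8a configuration on an unproven copper-catalysed conjugate addition. The chosen route confines that risk to the simplest nucleophile on a substrate made in four reliable steps, with a resolution route behind it; a failure of the key step of Alternative 2 leaves nothing to build on.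

**Alternative 3:** rhodium [5+2] of a tethered alkene–vinylcyclopropane.
- Disconnection: the bonds C3a–C8a and C7–C8 are cut, opening both rings to the acyclic ene–vinylcyclopropane A8. It has a 1,1-disubstituted alkene (C8=C8a with the methyl) tethered through C1–C2–C3 to a vinylcyclopropane (C3a=C4; cyclopropane C5, C6, C7 with the methyl on C6), with the C3 silyl ether in place.
- Forward key step: [Rh(CO)2Cl]2 would effect the intramolecular [5+2] cycloaddition to the cis-fused hydroazulene A7.
- For it: both rings form in one step, and the cis ring fusion is an intrinsic outcome of the tethered cycloaddition, which is firmer than the protonation used in the chosen route. The C3 stereocentre can relay to C3a and C8a.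
- Against it: A8 needs an enantioselective synthesis of an acyclic tertiary carbinol and a stereodefined 2-methylcyclopropane, which means a long linear sequence. 1,1-Disubstituted alkenes are sluggish two-carbon partners, and the substituted cyclopropane must cleave regioselectively. A7 has a C4=C5 alkene and no C4 oxygen, so an allylic oxidation with transposition (Schenck ene type) must place oxygen on the concave face at C4 while removing hydrogen from C6 and not from C3a. The silyl ether blocks the directing role of the C3 hydroxyl.
- Comparison: ring-fusion control is better in Alternative 3. The chosen route reaches the bicyclic core in far fewer steps and uses the free C3 hydroxyl to deliver the C4 oxygen to the hindered face.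

Key step: step 3

## Route

Step 1
Reactants: 1 3-(4-methylphenyl)propanoic acid
Product: 2 3-(4-methylphenyl)propanoyl chloride
Conditions: (COCl)2 (1.3 equiv), DMF (cat.), CH2Cl2, 0 °C to rt; evaporation
Reagents that add atoms: oxalyl chloride, O=C(Cl)C(=O)Cl
Why: Standard acid chloride formation through the DMF-derived chloroiminium ion; the by-products are gases and crude 2 is used directly.

Step 2
Reactants: 2 3-(4-methylphenyl)propanoyl chloride
Product: 3 1-diazo-4-(4-methylphenyl)butan-2-one
Conditions: CH2N2 (3 equiv, ethereal), Et2O, 0 °C to rt
Reagents that add atoms: diazomethane, C=[N+]=[N-]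
Why: Acylation of diazomethane, the first stage of the Arndt–Eistert sequence; a second equivalent of diazomethane takes up the HCl, which prevents formation of the chloromethyl ketone.

Step 3
Reactants: 3 1-diazo-4-(4-methylphenyl)butan-2-one
Product: 5 racemic 6-methyl-3,8a-dihydroazulen-1(2H)-one, via norcaradiene valence isomer 4 (not isolated)
Conditions: Rh2(OAc)4 (0.5 mol %), CH2Cl2, reflux, slow addition of 3 at high dilution; filtration through neutral alumina
Reagents that add atoms: none
Why: Rh2(OAc)4 extrudes nitrogen from 3, and the electrophilic rhodium ketocarbenoid adds to the ipso–ortho π bond of the tolyl ring, forming C3a–C8a and C3a–C4 in norcaradiene 4; disrotatory 6π electrocyclic opening of 4 then cleaves the former ipso–ortho bond C4–C8a and gives cycloheptatriene 5. The closest known reaction type is the intramolecular Buchner reaction of 1-diazo-4-arylbutan-2-ones under dirhodium carboxylate catalysis, an established entry to dihydroazulenones. The cyclopentanone closes in the cyclopropanation as a five-membered ring through the three-atom tether (bond C3a–C8a to the ipso carbon), whereas the seven-membered ring is not closed by cyclisation but arises by one-carbon enlargement of the benzene ring in the electrocyclic opening. The one new stereocentre (C3a) forms without control under the achiral catalyst, which does not matter because step 4 removes it. The step needs chemoselectivity for arene addition over benzylic C–H insertion and over formal aromatic substitution: insertion would have to close a four-membered ring, the tether holds the carbenoid over the ipso–ortho bond, and the electron-rich tolyl ring together with carboxylate ligands favours cyclopropanation. No regiochemical question arises, because the two ortho positions of the para-substituted ring are equivalent. Slow addition at high dilution should suppress carbene dimerisation, and acid-free handling avoids rearrangement of 5 to an isomeric bicyclic aryl ketone.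

Step 4
Reactants: 5 racemic 6-methyl-3,8a-dihydroazulen-1(2H)-one
Product: 6 6-methyl-3,4-dihydroazulen-1(2H)-one
Conditions: Et3N (0.2 equiv), CH2Cl2, rt
Reagents that add atoms: none
Why: Et3N removes the doubly activated C3a–H (α to the ketone and allylic), and the extended enolate is reprotonated at C8 under equilibrating conditions, which brings the alkene into conjugation (C3a=C8a) and erases the stereocentre of 5. This base-mediated isomerisation to the 3,4-dihydro isomer is the usual follow-up to the Buchner cyclisation.

Step 5
Reactants: 6 6-methyl-3,4-dihydroazulen-1(2H)-one
Product: 8 (3aR,8aS)-6,8a-dimethyl-1,2,8,8a-tetrahydroazulen-3(3aH)-one, via dimethylaluminium trienolate 7 (not isolated)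
Conditions: Me3Al (2 equiv), Cu(OTf)2 (5 mol %), O,O′-(1,1′-binaphthalene-2,2′-diyl) N,N-bis(1-phenylethyl)phosphoramidite (10 mol %, antipode fixed by screening), Et2O, −30 °C; then aq. NH4Cl, −78 °C to 0 °C
Reagents that add atoms: trimethylaluminium, C[Al](C)C
Why: Proposed new method: copper-catalysed asymmetric conjugate addition of Me3Al is established for β-substituted (trisubstituted) cyclic enones, where it creates all-carbon quaternary centres, but not for a tetrasubstituted enone such as 6; Cu(OTf)2 should be reduced by Me3Al to a monovalent copper–phosphoramidite methyl species that binds the aluminium-activated C3a=C8a bond on the face chosen by the ligand and transfers methyl to C8a by oxidative addition and reductive elimination, giving trienolate 7; the flat, ring-tied dienyl α-substituent and the extra conjugation should make 6 less hindered and more electrophilic than an ordinary tetrasubstituted enone; C8a (S in 8, R in 16 by a change of priority only) is set by the ligand antipode, and kinetic α-protonation of 7 at C3a should give the β,γ-unsaturated ketone with 3a-H cis to the new methyl, the usual outcome when ring-fusion enolates from conjugate additions are protonated.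

Step 6
Reactants: 8 (3aR,8aS)-6,8a-dimethyl-1,2,8,8a-tetrahydroazulen-3(3aH)-one
Product: 9 (3R,3aR,8aS)-6,8a-dimethyl-3-(propan-2-yl)-1,2,3,3a,8,8a-hexahydroazulen-3-ol
Conditions: iPrMgCl (2 equiv), CeCl3 (2 equiv, anhydrous, pre-stirred), THF, −78 °C
Reagents that add atoms: isopropylmagnesium chloride, CC(C)[Mg]Cl
Why: The organocerium reagent formed from iPrMgCl and CeCl3 is strongly nucleophilic but weakly basic, which suppresses enolisation of the acidic C3a–H and β-hydride reduction; such 1,2-additions to enolisable cyclopentanones are well known. The reagent should approach C3 on the convex face of the cis-fused bicycle, anti to the C3a–C4 bond, so the hydroxyl ends on the concave face, cis to C4 and trans to 3a-H (3R).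

Step 7
Reactants: 9 (3R,3aR,8aS)-6,8a-dimethyl-3-(propan-2-yl)-1,2,3,3a,8,8a-hexahydroazulen-3-ol
Product: 10 (3R,3aS,4S,5R,8aS)-4,5-epoxy-6,8a-dimethyl-3-(propan-2-yl)-1,2,3,3a,4,5,8,8a-octahydroazulen-3-ol
Conditions: VO(acac)2 (5 mol %), t-BuOOH (1.5 equiv, anhydrous in decane), toluene, 0 °C to rt
Reagents that add atoms: tert-butyl hydroperoxide, CC(C)(C)OO
Why: Hydroxyl-directed epoxidation: the vanadate ester of the tertiary homoallylic alcohol should deliver the peroxide oxygen to the nearer C4=C5 bond, in preference to the remote C6=C7 bond, and to its concave face, where the 3-OH sits; this sets C4 and C5. Because the epoxide oxygen and the hydroxyl are syn, the alcohol cannot open the vinyl epoxide from the back, and the neutral conditions should spare the diene monoepoxide.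

Step 8
Reactants: 10 (3R,3aS,4S,5R,8aS)-4,5-epoxy-6,8a-dimethyl-3-(propan-2-yl)-1,2,3,3a,4,5,8,8a-octahydroazulen-3-ol
Product: 11 (3R,3aS,4R,8aR)-6,8a-dimethyl-3-(propan-2-yl)-1,2,3,3a,4,7,8,8a-octahydroazulene-3,4-diol
Conditions: SmI2 (2.5 equiv), THF–MeOH, −78 °C
Reagents that add atoms: none
Why: SmI2 transfers an electron to the vinyl epoxide, the allylic C5–O bond breaks, a second electron gives an allylic organosamarium held by the C4 alkoxide, and protonation by MeOH at the remote terminus C7 moves the alkene to C5=C6; this reductive 1,4-opening of vinyl epoxides to allylic alcohols is a known SmI2 reaction. The C4–O bond is untouched, so its configuration is kept (the descriptor changes from S to R by priority only), and the ring fixes the alkene geometry.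

Step 9
Reactants: 12 isovanillic acid (3-hydroxy-4-methoxybenzoic acid)
Product: 14 3-[(tert-butyldimethylsilyl)oxy]-4-methoxybenzoic acid, via bis-silylated silyl ester 13 (not isolated)
Conditions: TBSCl (2.5 equiv), imidazole (5 equiv), DMF, rt; then AcOH–THF–H2O (3:1:1), rt
Reagents that add atoms: tert-butyldimethylsilyl chloride, CC(C)(C)[Si](C)(C)Cl
Why: Silylation of both acidic hydroxyls followed by selective hydrolysis of the much more labile silyl ester is the usual way to an O-silylated hydroxybenzoic acid; the aryl silyl ether should survive dilute aqueous acetic acid.

Step 10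
Reactants: 11 (3R,3aS,4R,8aR)-6,8a-dimethyl-3-(propan-2-yl)-1,2,3,3a,4,7,8,8a-octahydroazulene-3,4-diol; 14 3-[(tert-butyldimethylsilyl)oxy]-4-methoxybenzoic acid
Product: 15 (3R,3aS,4R,8aR)-3-hydroxy-6,8a-dimethyl-3-(propan-2-yl)-1,2,3,3a,4,7,8,8a-octahydroazulen-4-yl 3-[(tert-butyldimethylsilyl)oxy]-4-methoxybenzoate
Conditions: DCC (1.3 equiv), DMAP (0.2 equiv), CH2Cl2, 0 °C to rt
Reagents that add atoms: none
Why: Steglich esterification: the DMAP-derived acylpyridinium ion should acylate the secondary allylic C4 hydroxyl, while the tertiary C3 hydroxyl is too hindered to react. No stereocentre is touched, and the neutral conditions avoid ionisation of the allylic system.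

Step 11
Reactants: 15 (3R,3aS,4R,8aR)-3-hydroxy-6,8a-dimethyl-3-(propan-2-yl)-1,2,3,3a,4,7,8,8a-octahydroazulen-4-yl 3-[(tert-butyldimethylsilyl)oxy]-4-methoxybenzoate
Product: 16 (3R,3aS,4R,8aR)-3-hydroxy-6,8a-dimethyl-3-(propan-2-yl)-1,2,3,3a,4,7,8,8a-octahydroazulen-4-yl 3-hydroxy-4-methoxybenzoate (CNP0210850.1)
Conditions: Bu4NF (1.1 equiv), AcOH (1.1 equiv), THF, 0 °C
Reagents that add atoms: none
Why: Fluoride cleaves the aryl silyl ether rapidly at 0 °C (strong Si–F bond, phenoxide leaving group); AcOH buffers the phenoxide, so the allylic benzoate should neither be cleaved nor migrate to the tertiary hydroxyl.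

## Compound list

1 | 3-(4-methylphenyl)propanoic acid | Cc1ccc(CCC(=O)O)cc1 | starting material
2 | 3-(4-methylphenyl)propanoyl chloride | Cc1ccc(CCC(=O)Cl)cc1 | intermediate
3 | 1-diazo-4-(4-methylphenyl)butan-2-one | Cc1ccc(CCC(=O)C=[N+]=[N-])cc1 | intermediate
4 | norcaradiene valence isomer of 5 (racemic; cyclopropane spanning C3a, C4 and C8a, C3 ketone, C5=C6 and C7=C8, methyl on C6) | O=C1CCC23C=CC(C)=CC2C13 | intermediate (not isolated)
5 | racemic 6-methyl-3,8a-dihydroazulen-1(2H)-one (target numbering: C3 ketone, 3a-H, C4=C5, C6=C7, C8=C8a) | O=C1CCC2=CC=C(C)C=CC12 | intermediate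
6 | 6-methyl-3,4-dihydroazulen-1(2H)-one (target numbering: C3 ketone, C3a=C8a, C4=C5, C6=C7, C8 methylene) | O=C1CCC2=C1C=CC(C)=CC2 | intermediate
7 | dimethylaluminium (8aS)-6,8a-dimethyl-1,2,8,8a-tetrahydroazulen-3-olate (trienolate) | C1=CC(C)=CC[C@]2(C)CCC(O[Al](C)C)=C12 | intermediate (not isolated)
8 | (3aR,8aS)-6,8a-dimethyl-1,2,8,8a-tetrahydroazulen-3(3aH)-one (cis-fused) | C1=CC(C)=CC[C@]2(C)CCC(=O)[C@H]12 | intermediate
9 | (3R,3aR,8aS)-6,8a-dimethyl-3-(propan-2-yl)-1,2,3,3a,8,8a-hexahydroazulen-3-ol | C1=CC(C)=CC[C@]2(C)CC[C@@](O)(C(C)C)[C@H]12 | intermediate
10 | (3R,3aS,4S,5R,8aS)-4,5-epoxy-6,8a-dimethyl-3-(propan-2-yl)-1,2,3,3a,4,5,8,8a-octahydroazulen-3-ol (epoxide syn to 3-OH) | O1[C@@H]2[C@H]1C(C)=CC[C@]3(C)CC[C@@](O)(C(C)C)[C@H]23 | intermediate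
11 | (3R,3aS,4R,8aR)-6,8a-dimethyl-3-(propan-2-yl)-1,2,3,3a,4,7,8,8a-octahydroazulene-3,4-diol | O[C@@H]1C=C(C)CC[C@]2(C)CC[C@@](O)(C(C)C)[C@H]12 | intermediate
12 | isovanillic acid (3-hydroxy-4-methoxybenzoic acid) | COc1ccc(C(=O)O)cc1O | starting material
13 | tert-butyldimethylsilyl 3-[(tert-butyldimethylsilyl)oxy]-4-methoxybenzoate | COc1ccc(C(=O)O[Si](C)(C)C(C)(C)C)cc1O[Si](C)(C)C(C)(C)C | intermediate (not isolated)
14 | 3-[(tert-butyldimethylsilyl)oxy]-4-methoxybenzoic acid | COc1ccc(C(=O)O)cc1O[Si](C)(C)C(C)(C)C | intermediate
15 | (3R,3aS,4R,8aR)-3-hydroxy-6,8a-dimethyl-3-(propan-2-yl)-1,2,3,3a,4,7,8,8a-octahydroazulen-4-yl 3-[(tert-butyldimethylsilyl)oxy]-4-methoxybenzoate | COc1ccc(C(=O)O[C@@H]2C=C(C)CC[C@]3(C)CC[C@@](O)(C(C)C)[C@H]23)cc1O[Si](C)(C)C(C)(C)C | intermediate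
16 | (3R,3aS,4R,8aR)-3-hydroxy-6,8a-dimethyl-3-(propan-2-yl)-1,2,3,3a,4,7,8,8a-octahydroazulen-4-yl 3-hydroxy-4-methoxybenzoate (CNP0210850.1) | COc1ccc(C(=O)O[C@@H]2C=C(C)CC[C@]3(C)CC[C@@](O)(C(C)C)[C@H]23)cc1O | target

## Step count and least certain steps

Total step count: 11. Longest linear sequence: 10 steps (steps 1 to 8, 10 and 11, from 1 to 16); step 9 is a one-step side branch.

**Step 5 (proposed new method).** The catalytic cycle may fail to turn over at the tetrasubstituted C3a=C8a bond, Me3Al may add 1,2 to the ketone, the enantioselectivity may be low (its sense cannot be predicted), and the protonation of 7 may give poor cis/trans control at the ring fusion or let the diene slip into conjugation. The fallback uses known chemistry, sets out from 6 and comes back at 9. Stoichiometric Me2CuLi with BF3·OEt2 in Et2O at −78 °C, a known way to add methyl to ring-fusion tetrasubstituted enones, followed by cold protonation, should give the racemic cis-fused ketone F1. Addition of iPrMgCl–CeCl3 as in step 6 should give the racemic alcohol F2, which is resolved by preparative chromatography on a chiral stationary phase to 9. If the trans-fused epimer accompanies the cis one, the epimers are separated at this alcohol stage and the unwanted ketone epimer is returned to the enolate (LiN(SiMe3)2, −78 °C) for reprotonation.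

**Step 3 (key step).** The carbenoid may be diverted into formal aromatic C–H substitution or into dimerisation, and traces of acid may rearrange the cycloheptatriene during isolation. The fallback sets out from 1 and comes back at 6; it replaces arene cyclopropanation by alkene cyclopropanation. Birch reduction of 1 (Li, liquid NH3, t-BuOH, THF, −78 °C) should give 3-(4-methylcyclohexa-1,4-dien-1-yl)propanoic acid F3. (COCl)2 should convert it into the acid chloride F4, and ethereal diazomethane into the diazoketone F5. With Rh2(OAc)4 or Cu(acac)2 the carbenoid can only cyclopropanate the tethered trisubstituted alkene, giving the tricyclic cyclopropyl ketone F6, which holds the same cyclopropane as 4. Addition of Br2 to the remaining alkene should give the dibromide F7. Double dehydrobromination with DBU should form norcaradiene 4, which opens to 5 and is isomerised by the same base to 6.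

**Step 7.** Oxygen delivery may go to the more electron-rich C6=C7 bond, the tertiary hydroxyl may bind vanadium too slowly, and the diene monoepoxide may rearrange on the Lewis-acidic metal. The fallback sets out from 9 and comes back at 11, bypassing 10 and step 8; it tethers the oxygen nucleophile. KN(SiMe3)2 and di-tert-butyl dicarbonate should give the tert-butyl carbonate F8. IBr in toluene at −80 °C should close the cyclic iodocarbonate F9, in which the carbonate oxygen has attacked C4 from the concave face, anti to the iodonium ion; a 1,4-iodocarbonate with iodine at C7 would serve equally. Bu3SnH with AIBN should reduce the allylic iodide through the C5–C6–C7 allyl radical, with hydrogen transfer to the less hindered C7, to the cyclic carbonate F10. K2CO3 in MeOH then releases 11.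

**Step 8.** The allylic organosamarium may be protonated at C5 and not at C7, which would leave the alkene at C6=C7, or the allylic alcohol may be over-reduced. The fallback sets out from 10 and comes back at 11; it replaces single-electron cleavage by polar SN2′ hydride delivery. i-Bu2AlH (3 equiv) in hexane–CH2Cl2 at −78 °C should add hydride to C7 with allylic transposition and opening of the C5–O bond, a known reduction mode of vinyl epoxides. This fallback makes no compound outside the list (F0).

## Further compounds

F1 | step 5 | racemic (3aR*,8aS*)-6,8a-dimethyl-1,2,8,8a-tetrahydroazulen-3(3aH)-one (racemate of 8) | C1=CC(C)=CC[C@]2(C)CCC(=O)[C@H]12.C1=CC(C)=CC[C@@]2(C)CCC(=O)[C@@H]12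
F2 | step 5 | racemic (3R*,3aR*,8aS*)-6,8a-dimethyl-3-(propan-2-yl)-1,2,3,3a,8,8a-hexahydroazulen-3-ol (racemate of 9) | C1=CC(C)=CC[C@]2(C)CC[C@@](O)(C(C)C)[C@H]12.C1=CC(C)=CC[C@@]2(C)CC[C@](O)(C(C)C)[C@@H]12
F3 | step 3 | 3-(4-methylcyclohexa-1,4-dien-1-yl)propanoic acid | CC1=CCC(CCC(=O)O)=CC1
F4 | step 3 | 3-(4-methylcyclohexa-1,4-dien-1-yl)propanoyl chloride | CC1=CCC(CCC(=O)Cl)=CC1
F5 | step 3 | 1-diazo-4-(4-methylcyclohexa-1,4-dien-1-yl)butan-2-one | CC1=CCC(CCC(=O)C=[N+]=[N-])=CC1
F6 | step 3 | racemic tricyclic cyclopropyl ketone (cyclopropane spanning C3a, C4 and C8a; C3 ketone; C6=C7 with methyl on C6; ring fusion fixed by the cyclopropane) | O=C1CCC23CC=C(C)CC2C13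
F7 | step 3 | racemic 6,7-dibromide of F6 (trans addition) | O=C1CCC23CC(Br)C(C)(Br)CC2C13
F8 | step 7 | tert-butyl (3R,3aR,8aS)-6,8a-dimethyl-3-(propan-2-yl)-1,2,3,3a,8,8a-hexahydroazulen-3-yl carbonate | C1=CC(C)=CC[C@]2(C)CC[C@@](OC(=O)OC(C)(C)C)(C(C)C)[C@H]12
F9 | step 7 | cyclic iodocarbonate (six-membered carbonate bridging O3 and O4 on the concave face, iodine at C5 anti to O4, C6=C7 alkene) | O=C1O[C@@H]2[C@@H](I)C(C)=CC[C@]3(C)CC[C@@](O1)(C(C)C)[C@H]23
F10 | step 7 | cyclic carbonate of diol 11 (six-membered carbonate bridging O3 and O4, C5=C6 alkene) | O=C1O[C@@H]2C=C(C)CC[C@]3(C)CC[C@@](O1)(C(C)C)[C@H]23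
F0 | step 8 | none | none
A1 | alternative 1 | bicyclic cycloheptadiene with C3 ethylene ketal, C4 tert-butyldimethylsilyl enol ether, C6 methyl ester and C8a methyl | COC(=O)C1=CC[C@]2(C)CCC3(OCCO3)C2=C(O[Si](C)(C)C(C)(C)C)C1
A2 | alternative 1 | methyl 2-diazobut-3-enoate | C=CC(=[N+]=[N-])C(=O)OC
A3 | alternative 1 | 6-[1-(tert-butyldimethylsilyloxy)ethenyl]-7-methyl-1,4-dioxaspiro[4.4]non-6-ene | C=C(O[Si](C)(C)C(C)(C)C)C1=C(C)CCC12OCCO2
A4 | alternative 2 | cis-fused 3-hydroxy-3-isopropyl-6,8a-dimethyl-2,3,3a,7,8,8a-hexahydroazulen-4(1H)-one | O=C2C=C(C)CC[C@]3(C)CC[C@@](O)(C(C)C)[C@H]23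
A5 | alternative 2 | 3,6-dimethylcyclohepta-2,6-dien-1-one | CC1=CC(=O)C=C(C)CC1
A6 | alternative 2 | 1-(propan-2-yl)cyclopropan-1-ol | CC(C)C1(O)CC1
A7 | alternative 3 | cis-fused 3-isopropyl-6,8a-dimethyl-3-(triethylsilyloxy)-1,2,3,3a,6,7,8,8a-octahydroazulene | C1=C[C@@H](C)CC[C@]2(C)CC[C@@](O[Si](CC)(CC)CC)(C(C)C)[C@H]12
A8 | alternative 3 | triethyl{[(1E)-6-methyl-1-(trans-2-methylcyclopropyl)-3-(propan-2-yl)hepta-1,6-dien-3-yl]oxy}silane | C=C(C)CC[C@@](O[Si](CC)(CC)CC)(C(C)C)/C=C/[C@H]1C[C@@H]1C
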